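**Retrosynthetic overview** (numbering: cyclopenta[c]pyran C1, O2, C3, C4, C4a, C5–C7, C7a; benzofuranone atoms primed)
1. The C2′–OAc bond is made last by acetoxylation of the aromatic 3-silyloxybenzofuran; the C1–C2′ bond is cut to a cyclic oxocarbenium ion (C1=O2+) and the silyl enol ether of 4-methylbenzofuran-3(2H)-one.
2. The isovaleryl ketone on C3 is traced back to a methyl ester, which leaves the three-carbon donor enolisable on one side only.
3. Key disconnection: the dihydropyran ring is opened across O2–C1 and C4–C4a into (5S)-5-methylcyclopent-1-ene-1-carbaldehyde and methyl 2-oxobutanoate; this [3+3] Michael addition/lactolisation copies the iridodial → nepetalactol closure of iridoid biosynthesis.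
4. Enabling feature: in the pyran ring, O2–C3(acyl)=C4(CH3) is the enol of a 1,2-dicarbonyl unit (C4 and O2 form a 1,3-bis-nucleophile), and C4a–C7a–C1 is, once C1 is taken back to the aldehyde level, the 1,3-bis-electrophile C4a=C7a–C1=O of a cyclopentene carbaldehyde.
5. Ring order: cyclopentene (metathesis of methylenated (S)-citronellal, which supplies C7) → dihydropyran (key step) → union with the separately made benzofuranone.

Key step: step 3

Remark: C1 of the lactol and its methyl acetals and C2′ of the coupling product are carried as mixtures, because C1 is set in step 8 and C2′ in step 10.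

Step 1
Reactants: 1 (S)-citronellal, (3S)-3,7-dimethyloct-6-enal
Product: 2 (3S)-3,7-dimethyl-2-methylideneoct-6-enal
Conditions: 37% aq. HCHO, pyrrolidine (10 mol%), EtCO2H (10 mol%), i-PrOH, 45 °C
Reagents that add atoms: formaldehyde, C=O
Why: Amine-catalysed Mannich condensation/elimination (α-methylenation of an aldehyde) installs the second alkene for ring closure, and the C3 stereocentre (the future C7) lies β to the carbonyl and is not touched.

Step 2
Reactants: 2 (3S)-3,7-dimethyl-2-methylideneoct-6-enal
Product: 3 (5S)-5-methylcyclopent-1-ene-1-carbaldehyde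
Conditions: second-generation Grubbs catalyst (H2IMes)(PCy3)Cl2Ru=CHPh (2 mol%), CH2Cl2, 40 °C
Reagents that add atoms: none
Why: Ring-closing metathesis of the 1,6-diene should close the cyclopentene with loss of volatile 2-methylpropene, the stereocentre being a spectator.

Step 3
Reactants: 3 (5S)-5-methylcyclopent-1-ene-1-carbaldehyde; 4 methyl 2-oxobutanoate
Product: 5 methyl (4aS,7S,7aR)-1-hydroxy-4,7-dimethyl-1,4a,5,6,7,7a-hexahydrocyclopenta[c]pyran-3-carboxylate (both C1 anomers)
Conditions: 4 (1.5 equiv, slow addition), pyrrolidine (20 mol%), PhCO2H (20 mol%), toluene, 0 → 25 °C; aq. NH4Cl work-up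
Reagents that add atoms: none
Why: Proposed new method: pyrrolidine condenses with the very electrophilic ketone of 4 to a 2-aminoacrylate-type enamine that can be nucleophilic only at C4, this adds in a Michael reaction to C4a of enal 3 (free or as its iminium ion), the enamine so formed at C7a–C1 is protonated and hydrolysed, and the C3 enol oxygen O2 closes onto the C1 aldehyde; the closest known reaction types are the Stork enamine addition to enals and the amine-catalysed Michael addition/hemiacetalisation of enolised 1,3-dicarbonyl donors with enals, and the sequence mirrors the iridodial → nepetalactol closure of iridoid biosynthesis. The dihydropyran ring closes by 6-exo-trig attack of O2 on the C1 carbonyl after the intermolecular C4–C4a bond has formed. C4a is controlled by the C7 methyl group, which sits pseudoaxial on the cyclopentene and sends the donor to the opposite face; C7a is controlled by the new C4a substituent, kinetic protonation occurring anti to it to give the cis ring fusion that the lactol then locks, and C1 is an inconsequential anomeric centre. The step needs 1,4- instead of 1,2-attack on the enal and a single nucleophilic carbon in the donor: the first is secured by the soft enamine/iminium pairing, the second by the ester on C3, which cannot enolise and also closes off the Michael/aldol pathway that a second ketone would open.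

Step 4
Reactants: 5 methyl (4aS,7S,7aR)-1-hydroxy-4,7-dimethyl-1,4a,5,6,7,7a-hexahydrocyclopenta[c]pyran-3-carboxylate
Product: 6 methyl (4aS,7S,7aR)-1-methoxy-4,7-dimethyl-1,4a,5,6,7,7a-hexahydrocyclopenta[c]pyran-3-carboxylate (both C1 anomers)
Conditions: MeOH, pyridinium p-toluenesulfonate (5 mol%), 25 °C
Reagents that add atoms: methanol, CO
Why: Acid-catalysed acetalisation of the lactol through the cyclic oxocarbenium ion masks C1 against the Grignard reagents of step 5 and installs the leaving group for step 8, the anomeric mixture being of no consequence.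

Step 5
Reactants: 6 methyl (4aS,7S,7aR)-1-methoxy-4,7-dimethyl-1,4a,5,6,7,7a-hexahydrocyclopenta[c]pyran-3-carboxylate
Product: 8 1-[(4aS,7S,7aR)-1-methoxy-4,7-dimethyl-1,4a,5,6,7,7a-hexahydrocyclopenta[c]pyran-3-yl]-3-methylbutan-1-one (both C1 anomers), via Weinreb amide 7 (not isolated)
Conditions: MeNHOMe·HCl (1.5 equiv), i-PrMgCl (3.0 equiv), THF, −20 °C; then i-BuMgBr (2.0 equiv), −20 → 0 °C; aq. NH4Cl
Reagents that add atoms: isobutylmagnesium bromide, CC(C)C[Mg]Br
Why: Aminolysis of the ester by Me(MeO)NMgCl gives the Weinreb amide, whose chelated tetrahedral adduct with i-BuMgBr releases the isovaleryl ketone only on work-up (Weinreb ketone synthesis), while the acetal, the enol ether and all stereocentres stay untouched.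

Step 6
Reactants: 9 1-(2-hydroxy-6-methylphenyl)ethan-1-one
Product: 11 4-methyl-1-benzofuran-3(2H)-one, via bromoketone 10 (not isolated)
Conditions: CuBr2 (2.1 equiv), EtOAc/CHCl3, reflux; then NaOAc, EtOH, reflux
Reagents that add atoms: none
Why: α-Bromination of the aryl methyl ketone with CuBr2 followed by base-mediated intramolecular O-alkylation of the phenol (5-exo-tet) should give the benzofuranone.

Step 7
Reactants: 11 4-methyl-1-benzofuran-3(2H)-one
Product: 12 trimethyl[(4-methyl-1-benzofuran-3-yl)oxy]silane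
Conditions: Me3SiOTf (1.1 equiv), Et3N (1.5 equiv), CH2Cl2, 0 °C
Reagents that add atoms: trimethylsilyl trifluoromethanesulfonate, C[Si](C)(C)OS(=O)(=O)C(F)(F)F
Why: Soft enolisation and O-silylation of the ketone (silyl enol ether formation) is driven by aromatisation to the benzofuran.

Step 8
Reactants: 8 1-[(4aS,7S,7aR)-1-methoxy-4,7-dimethyl-1,4a,5,6,7,7a-hexahydrocyclopenta[c]pyran-3-yl]-3-methylbutan-1-one; 12 trimethyl[(4-methyl-1-benzofuran-3-yl)oxy]silane
Product: 13 2-[(1R,4aS,7S,7aR)-4,7-dimethyl-3-(3-methylbutanoyl)-1,4a,5,6,7,7a-hexahydrocyclopenta[c]pyran-1-yl]-4-methyl-1-benzofuran-3(2H)-one (both C2′ epimers)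
Conditions: Me3SiOTf (0.2 equiv), CH2Cl2, −78 → −40 °C; aq. NaHCO3
Reagents that add atoms: none
Why: Mukaiyama-type addition of the silyl enol ether to the cyclic oxocarbenium ion C1=O2+ released from the mixed acetal forms the C1–C2′ bond, the nucleophile attacking the convex face of the cis-fused bicycle, syn to H-7a and anti to the cyclopentane carbon C7, which sets C1 as R, while C2′ forms as an epimer mixture that step 9 erases.

Step 9
Reactants: 13 2-[(1R,4aS,7S,7aR)-4,7-dimethyl-3-(3-methylbutanoyl)-1,4a,5,6,7,7a-hexahydrocyclopenta[c]pyran-1-yl]-4-methyl-1-benzofuran-3(2H)-one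
Product: 14 1-{(1R,4aS,7S,7aR)-4,7-dimethyl-1-[4-methyl-3-(trimethylsilyloxy)-1-benzofuran-2-yl]-1,4a,5,6,7,7a-hexahydrocyclopenta[c]pyran-3-yl}-3-methylbutan-1-one
Conditions: Me3SiCl (1.5 equiv), Et3N (2.0 equiv), DMF, 25–40 °C; pentane extraction
Reagents that add atoms: chlorotrimethylsilane, C[Si](C)(C)Cl
Why: Silyl enol ether formation under conditions that touch only the far more acidic benzofuranone C2′–H (its enol is an aromatic benzofuran) should give one planar enol ether from both C2′ epimers and leave the isovaleryl ketone alone.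

Step 10
Reactants: 14 1-{(1R,4aS,7S,7aR)-4,7-dimethyl-1-[4-methyl-3-(trimethylsilyloxy)-1-benzofuran-2-yl]-1,4a,5,6,7,7a-hexahydrocyclopenta[c]pyran-3-yl}-3-methylbutan-1-one
Product: 15 (2S)-2-[(1R,4aS,7S,7aR)-4,7-dimethyl-3-(3-methylbutanoyl)-1,4a,5,6,7,7a-hexahydrocyclopenta[c]pyran-1-yl]-4-methyl-3-oxo-2,3-dihydro-1-benzofuran-2-yl acetate (CNP0168042.1)
Conditions: Pb(OAc)4 (1.1 equiv), CH2Cl2, −40 → 0 °C
Reagents that add atoms: lead tetraacetate, CC(=O)O[Pb](OC(C)=O)(OC(C)=O)OC(C)=O
Why: α-Acetoxylation of a silyl enol ether with lead tetraacetate (the lead variant of the Rubottom oxidation) forms the C2′–OAc bond directly at the nucleophilic benzofuran carbon with loss of Me3SiOAc, and C2′ is expected to be set as S by 1,3-allylic strain control from C1 (with H-1 eclipsing the C2′=C3′ bond next to the OSiMe3 group, the C–O bond forms on the face anti to the C1–C7a bond and flanked by O2), while the acyl-substituted enol ether C3=C4 of the pyran is too electron-poor to compete.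

**Compound list**
1 | (S)-citronellal, (3S)-3,7-dimethyloct-6-enal | C[C@@H](CCC=C(C)C)CC=O | starting material
2 | (3S)-3,7-dimethyl-2-methylideneoct-6-enal | O=CC(=C)[C@@H](C)CCC=C(C)C | intermediate
3 | (5S)-5-methylcyclopent-1-ene-1-carbaldehyde | O=CC1=CCC[C@@H]1C | intermediate
4 | methyl 2-oxobutanoate | CCC(=O)C(=O)OC | starting material
5 | methyl (4aS,7S,7aR)-1-hydroxy-4,7-dimethyl-1,4a,5,6,7,7a-hexahydrocyclopenta[c]pyran-3-carboxylate (C1 anomers) | OC1OC(C(=O)OC)=C(C)[C@H]2CC[C@H](C)[C@H]21 | intermediate
6 | methyl (4aS,7S,7aR)-1-methoxy-4,7-dimethyl-1,4a,5,6,7,7a-hexahydrocyclopenta[c]pyran-3-carboxylate (C1 anomers) | COC1OC(C(=O)OC)=C(C)[C@H]2CC[C@H](C)[C@H]21 | intermediate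
7 | (4aS,7S,7aR)-N,1-dimethoxy-N,4,7-trimethyl-1,4a,5,6,7,7a-hexahydrocyclopenta[c]pyran-3-carboxamide (Weinreb amide, not isolated) | COC1OC(C(=O)N(C)OC)=C(C)[C@H]2CC[C@H](C)[C@H]21 | intermediate
8 | 1-[(4aS,7S,7aR)-1-methoxy-4,7-dimethyl-1,4a,5,6,7,7a-hexahydrocyclopenta[c]pyran-3-yl]-3-methylbutan-1-one (C1 anomers) | COC1OC(C(=O)CC(C)C)=C(C)[C@H]2CC[C@H](C)[C@H]21 | intermediate
9 | 1-(2-hydroxy-6-methylphenyl)ethan-1-one | CC(=O)c1c(C)cccc1O | starting material
10 | 2-bromo-1-(2-hydroxy-6-methylphenyl)ethan-1-one (not isolated) | O=C(CBr)c1c(C)cccc1O | intermediate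
11 | 4-methyl-1-benzofuran-3(2H)-one | O=C1COc2cccc(C)c12 | intermediate
12 | trimethyl[(4-methyl-1-benzofuran-3-yl)oxy]silane | C[Si](C)(C)Oc1coc2cccc(C)c12 | intermediate
13 | 2-[(1R,4aS,7S,7aR)-4,7-dimethyl-3-(3-methylbutanoyl)-1,4a,5,6,7,7a-hexahydrocyclopenta[c]pyran-1-yl]-4-methyl-1-benzofuran-3(2H)-one (C2′ epimers) | O=C1c2c(C)cccc2OC1[C@@H]1OC(C(=O)CC(C)C)=C(C)[C@H]2CC[C@H](C)[C@H]21 | intermediate
14 | 1-{(1R,4aS,7S,7aR)-4,7-dimethyl-1-[4-methyl-3-(trimethylsilyloxy)-1-benzofuran-2-yl]-1,4a,5,6,7,7a-hexahydrocyclopenta[c]pyran-3-yl}-3-methylbutan-1-one | C[Si](C)(C)Oc1c([C@@H]3OC(C(=O)CC(C)C)=C(C)[C@H]4CC[C@H](C)[C@H]43)oc2cccc(C)c12 | intermediate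
15 | (2S)-2-[(1R,4aS,7S,7aR)-4,7-dimethyl-3-(3-methylbutanoyl)-1,4a,5,6,7,7a-hexahydrocyclopenta[c]pyran-1-yl]-4-methyl-3-oxo-2,3-dihydro-1-benzofuran-2-yl acetate | CC(=O)O[C@]1([C@@H]2OC(C(=O)CC(C)C)=C(C)[C@H]3CC[C@H](C)[C@H]32)Oc2cccc(C)c2C1=O | target

**Total step count:** 10 steps.
**Longest linear sequence:** 8 steps (steps 1, 2, 3, 4, 5, 8, 9 and 10, from (S)-citronellal).

**Steps most likely to fail**

1. Step 3 (bears the label "Proposed new method:"). What may go wrong: self-aldol condensation of the keto ester outrunning the cross-reaction, 1,2-addition to the hindered α-branched enal instead of conjugate addition, or eroded face selectivity at C4a. Fallback, which replaces the catalytic conjugate addition by a stoichiometric cycloaddition of known type: it sets out from 3. Compound 4 and pyrrolidine (p-toluenesulfonic acid cat., toluene, azeotropic removal of water) give the preformed enamine methyl 2-(pyrrolidin-1-yl)but-2-enoate F1. This reacts with 3, acting as the 1-oxadiene O=C1–C7a=C4a, in an inverse-electron-demand hetero-Diels–Alder reaction (MeCN, 25–60 °C), the classical outcome of enamines with enals. The aminal cycloadduct methyl (4aR,7S)-4,7-dimethyl-3-(pyrrolidin-1-yl)-3,4,4a,5,6,7-hexahydrocyclopenta[c]pyran-3-carboxylate F2 already holds the C4–C4a bond; aqueous AcOH hydrolysis opens it to the 1,5-keto aldehyde, which should close to lactol 5, where the route is rejoined.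

2. Step 10. What may go wrong: poor facial discrimination at the planar C2′, or loss of stereochemical information through an oxocarbenium ion at C2′ after plumbylation. Fallback, which replaces kinetic substrate control by a catalyst-controlled dynamic resolution: it sets out from 14. Dimethyldioxirane (acetone, −78 °C, Rubottom oxidation) should give, after loss of the silyl group, the hemiketal 2-[(1R,4aS,7S,7aR)-4,7-dimethyl-3-(3-methylbutanoyl)-1,4a,5,6,7,7a-hexahydrocyclopenta[c]pyran-1-yl]-2-hydroxy-4-methyl-1-benzofuran-3(2H)-one F3. Its C2′ epimers interconvert by ring–chain tautomerism through the open 1,2-diketone phenol. Acetylation with Ac2O and i-Pr2NEt under a chiral isothiourea acyl-transfer catalyst (benzotetramisole, 2-phenyl-2,3-dihydroimidazo[2,1-b][1,3]benzothiazole, in the enantiomer matched to the 2′S epimer) is an acylative dynamic kinetic resolution of the kind known for tetrasubstituted lactols, and should lead to 15.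

3. Step 8. What may go wrong: slow ionisation of the acetal, whose ring oxygen is tied into the enone, loss of H-7a from the oxocarbenium ion (elimination to a 4H-pyran), or erosion of face selectivity at C1. Fallback, which replaces the oxocarbenium addition by a condensation/conjugate-addition sequence: it sets out from 8. Hydrolysis (aq. AcOH, THF) gives the lactol 1-[(4aS,7S,7aR)-1-hydroxy-4,7-dimethyl-1,4a,5,6,7,7a-hexahydrocyclopenta[c]pyran-3-yl]-3-methylbutan-1-one F4. Its open-chain aldehyde tautomer condenses with 11 on basic Al2O3 (CH2Cl2, 25 °C, the standard aurone synthesis) to the enone (2Z)-4-methyl-2-{[(1R,2S,5S)-2-methyl-5-(6-methyl-3,4-dioxoheptan-2-yl)cyclopentyl]methylidene}-1-benzofuran-3(2H)-one F5. The diketone enol of this enone then re-closes the pyran by 6-exo-trig oxa-Michael addition to C1 (1,8-diazabicyclo[5.4.0]undec-7-ene cat., THF), a reversible step expected to place the benzofuranone on the convex face, and the route is rejoined at 13.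

**Further compounds**
F1 | step 3 | methyl 2-(pyrrolidin-1-yl)but-2-enoate | CC=C(N1CCCC1)C(=O)OC
F2 | step 3 | methyl (4aR,7S)-4,7-dimethyl-3-(pyrrolidin-1-yl)-3,4,4a,5,6,7-hexahydrocyclopenta[c]pyran-3-carboxylate | COC(=O)C1(N2CCCC2)OC=C2[C@@H](C)CC[C@@H]2C1C
F3 | step 10 | 2-[(1R,4aS,7S,7aR)-4,7-dimethyl-3-(3-methylbutanoyl)-1,4a,5,6,7,7a-hexahydrocyclopenta[c]pyran-1-yl]-2-hydroxy-4-methyl-1-benzofuran-3(2H)-one | O=C1c2c(C)cccc2OC1(O)[C@@H]1OC(C(=O)CC(C)C)=C(C)[C@H]2CC[C@H](C)[C@H]21
F4 | step 8 | 1-[(4aS,7S,7aR)-1-hydroxy-4,7-dimethyl-1,4a,5,6,7,7a-hexahydrocyclopenta[c]pyran-3-yl]-3-methylbutan-1-one | OC1OC(C(=O)CC(C)C)=C(C)[C@H]2CC[C@H](C)[C@H]21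
F5 | step 8 | (2Z)-4-methyl-2-{[(1R,2S,5S)-2-methyl-5-(6-methyl-3,4-dioxoheptan-2-yl)cyclopentyl]methylidene}-1-benzofuran-3(2H)-one | CC(C)CC(=O)C(=O)C(C)[C@H]1CC[C@H](C)[C@H]1/C=C1\Oc2cccc(C)c2C1=O
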